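**The clock.** If a unit in a chain leaves at a steady first-order rate, the share asked for, the selectivity, should follow rate times time.

in all of them: free monomer 0.020 M

| run | initiator | temperature | remark | time |
|---|---|---|---|---|
| winter | 27 µM | −30 °C | run made earlier |  |
| noon | 60 µM | −8 °C | run made earlier |  |
| alder | 40 µM | 0 °C |  | 25 min |
| larch | 40 µM |  | at −40 °C until 12 min, from then on at 0 °C | 25 min |
| cedar | 40 µM | −40 °C |  | 25 min |
| birch | 40 µM | −20 °C |  | 25 min |

- winter (time / min: monomer in chains / %, over-reaction product / %): 20.0: 8, 3; 40.0: 14, 2; 60.0: 19, 4; 80.0: 26, 3; 120: 30, 3
- noon (time / min: monomer in chains / %, over-reaction product / %): 5.00: 22, 7; 10.0: 34, 8; 15.0: 37, 16; 20.0: 35, 27; 25.0: 40, 30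

(each reading ± 2 percentage points)

- the flask that comes out highest in share of monomer in chains in all that became monomer in chains or over-reaction product, or "all alike" when all lie within 1.5 percentage points (alder / larch / cedar / birch / all alike)
- share of monomer in chains in all that became monomer in chains or over-reaction product, alder
- share of monomer in chains in all that became monomer in chains or over-reaction product, larch
- share of monomer in chains in all that became monomer in chains or over-reaction product, cedar
- share of monomer in chains in all that became monomer in chains or over-reaction product, birch



**Two readings.** In the noon run the product trails the chains, so I take it as made from them. The area under the noon chain curve, in fractions of the charge, is 7.40 min. Its last product reading then gives a rate of 0.0405 /min. The winter area is 22.0 min. Its product lies flat within the scatter, and I read that as small, not as an early offset. So its last reading gives 0.00136 /min, a rough value. I draw the logarithm of the rate straight in temperature through both runs. Cedar then has 2.92 × 10⁻⁴ /min, and over its time that gives 0.00729. This product of rate and time is my over-reaction clock.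

**The curve.** While chains grow steadily, product over chains equals the clock divided by 2. So the share starts at 100 % and falls with slope one over 2 per unit of clock. On this rule chains and product cross at a clock of 2. The knee comes as chains bend away from steady growth. The noon run ends at a clock of 1.01, where this rule says 66.4 % and the readings say 57.1 %. The rule therefore serves small clocks.

**My reckoning.** Cedar's clock gives 99.6 %. Birch has a clock of 0.159, so 92.6 %. Larch's warm stretch reads 1.81, larger than the clock at the end of the noon run, so I do not trust the rule for larch. Alder reads 3.48, larger again. I commit to cedar.

**The forecast.** It names birch, with alder 20 %, larch 39 %, cedar 68 % and birch 83 %. On cedar it says “the offset of about 3 dominates”, and there it parts from my reckoning.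

**The result.** The highest flask is cedar: alder 20.3 %, larch 44.4 %, cedar 99.5 %, birch 88.3 %.

    initiator → 2 initiating radical (k = 2.38 × 10⁻⁵ /s, Ea = 97.0 kJ/mol)
    free monomer + initiating radical → growing radical + monomer in chains (k = 2.16 × 10⁶ /M/s, Ea = 12.0 kJ/mol)
    free monomer + growing radical → monomer in chains + growing radical, rate k3*[growing radical]*[free monomer] (k = 97500 /M/s, Ea = 15.0 kJ/mol)
    2 growing radical → dead chain (k = 1.90 × 10⁶ /M/s, Ea = 14.0 kJ/mol)
    free monomer ⇌ dormant form (K = 0.498, k = 0.00342 /s, Ea = 70.0 kJ/mol, ΔH = 8.00 kJ/mol)
    monomer in chains → over-reaction product (k = 0.00187 /s, Ea = 71.0 kJ/mol)
    (constants at 0 °C)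

**Why they part.** Cedar's clock of 0.00729 stands behind the 99.5 %, and cedar holds 0.0146 % of over-reaction product after 25.0 min, with no offset. With the temperature taken off the step from chains to product, the gap between alder and cedar shrinks from 79 percentage points to 0.38 points. A neighbour flask like cedar, kept at −25 °C, has a clock of 0.0737, which gives 96.4 %. The computed flask gives 94.2 %.

The data stem from a simulated flask from invented constants, and the scatter is random.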